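The data were computed on assumed constants.

What I watched was a leftover: the product a run still had to give before it stopped.

| setting | Saturday's | Sunday's | Monday's | flask |
|---|---|---|---|---|
| substrate | 13 mM | 13 mM | 13 mM | 13 mM |
| partner | 19.5 mM | 19.5 mM | 29 mM | 19.5 mM |
| free catalyst | 91 µM | 140 µM | 65 µM | 65 µM |
| remark | run made earlier | run made earlier | run made earlier |  |

| run | time / min | product / % | substrate / % |
|---|---|---|---|
| Saturday's | 1.00 | 1 | 94 |
| Saturday's | 1.50 | 2 | 98 |
| Saturday's | 2.50 | 6 | 95 |
| Saturday's | 4.00 | 6 | 95 |
| Saturday's | 8.00 | 13 | 91 |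
| Saturday's | 12.0 | 14 | 87 |
| Sunday's | 2.00 | 4 | 95 |
| Sunday's | 4.00 | 6 | 91 |
| Sunday's | 6.00 | 12 | 89 |
| Sunday's | 8.00 | 11 | 85 |
| Sunday's | 10.0 | 16 | 83 |
| Sunday's | 12.0 | 20 | 80 |
| Monday's | 1.00 | 1 | 99 |
| Monday's | 2.00 | 8 | 97 |
| Monday's | 3.00 | 5 | 97 |
| Monday's | 6.00 | 10 | 94 |
| Monday's | 12.0 | 15 | 84 |

(readings scatter by 2 percentage points)



- apparent order in partner when 10% of the substrate are converted (percent change of the rate of making product for one percent more partner charged)

Sunday's run bent. I took the mean of product gained and substrate lost and got 11.5% at 6.00 min and 20.0% at 12.0 min. The second time is double the first, but the mean grew by a factor of 1.74, less than a straight line gives. So I supposed that the rate faded at first order, with the constant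

k = 0.0504 min⁻¹

Sunday's run then had a ceiling of 44.1% of its substrate. I scaled that ceiling with catalyst charged and got 20.5% for the flask. This ceiling, the product at which a flask stops once the fade is over, was the quantity I carried.

But was the scaling honest? For Saturday's run it gave 13.0% at 12.0 min, and I had read 14%. If the ceiling also scales with partner charged, Monday's run should reach 13.8% at 12.0 min, and I had read 15%. Both held within the scatter.

With P the product so far, the rate is then

rate = k (ceiling − P)

Raising the partner charge lifts the ceiling in proportion, so at fixed conversion

order in partner = ceiling / (ceiling − P)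

The zero of this scale is a flask without fade, whose order is one. Here P = 10%, so I reckoned 1.96. My doubt was k, which rests on two means with 2 percentage points of scatter on each reading, so I held that order loosely. The runs could not say whether partner or catalyst faded, but the reckoning needs neither, provided the fade is first order and its constant ignores the charges.

The forecast, made from the same runs, was 0.7, on the ground that “The curves are nearly straight up to 10% conversion”.

    partner → decomposed reagent (k = 0.0510 min⁻¹)
    catalyst intermediate C ⇌ catalyst intermediate D (K = 0.460, k = 330 min⁻¹)
    partner + free catalyst ⇌ catalyst intermediate A (K = 6.20 M⁻¹, k = 1.00 × 10⁵ M⁻¹ min⁻¹)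
    catalyst intermediate D → free catalyst + product (k = 1500 min⁻¹)
    catalyst intermediate B ⇌ released group + catalyst intermediate C (K = 0.0290 M, k = 55.0 min⁻¹)
    substrate + catalyst intermediate A ⇌ catalyst intermediate B (K = 120 M⁻¹, k = 2400 M⁻¹ min⁻¹)

The flask gave 1.7 at 12.1 min, below my 1.96 and above the zero of the scale. At 150 min decomposed reagent stood at 17.0 mM and partner at 0.0157% of its charge, with substrate at 80.6%. Against my ceiling of 20.5%, the product in that flask then stood at 19.4%.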